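**Strategy**

Everything rests on cutting C9–C10 and C8–O. In ring A the C3 oxygen is para to the quaternary C10, so ring A is a masked 2,4-dimethylphenol, and C8–C9 with O8 cis to C11 is a masked (Z)-trisubstituted alkene. Oxidation of the phenol with a chiral aryl-λ3-iodane lets C9 of the alkene add to C10 while the C12 acid traps C8: ring B and a γ-lactone close and C8, C9 and C10 are set in one operation. The precursor is (Z)-6-(3-hydroxy-2,6-dimethylphenyl)-4-methylhex-3-enoic acid (15), made by syn-carbocupration of propyne. The dienone product 16 then supplies the gem-dimethyl group, H5 and O6.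

Key step: step 9

Remark on the chemistry: labdane numbering is used throughout (ring A: C1–C5 and C10; ring B: C5–C10; C11–C12 the arm on C9; C17 on C8; C20 on C10). The target SMILES is read as 3R,5S,6R,8S,9R,10R: C20 and C17 lie on one face, H5, C11, O8 and O6 on the other, and O3 is equatorial and cis to C20.

Assumption: the sense of induction of the chiral iodane cannot be predicted; the reagent is taken as the enantiomer that delivers the drawn configuration in a test run.

**Route**

Step 1
Reactants: 1 2-bromo-1,3-dimethylbenzene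
Product: 2 1-(3-bromo-2,4-dimethylphenyl)ethan-1-one
Conditions: AcCl, AlCl3, CH2Cl2, 0 °C to rt
Reagents that add atoms: acetyl chloride, CC(Cl)=O
Why: Friedel–Crafts acylation goes to C4, which is ortho to one methyl group and para to the other, whereas C5 is meta to both and C2 is blocked.

Step 2
Reactants: 2 1-(3-bromo-2,4-dimethylphenyl)ethan-1-one
Product: 4 3-bromo-2,4-dimethylphenol, via aryl acetate 3 (not isolated)
Conditions: mCPBA, TFA (cat.), CH2Cl2, rt; then K2CO3, MeOH, rt
Reagents that add atoms: 3-chloroperbenzoic acid, OOC(=O)c1cccc(Cl)c1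
Why: In the Baeyer–Villiger oxidation the ortho-substituted aryl group migrates in preference to methyl, and methanolysis of the aryl acetate frees the phenol oxygen that becomes O3.

Step 3
Reactants: 4 3-bromo-2,4-dimethylphenol
Product: 5 (3-bromo-2,4-dimethylphenoxy)tri(propan-2-yl)silane
Conditions: TIPSCl, imidazole, DMF, rt
Reagents that add atoms: chlorotri(propan-2-yl)silane, CC(C)[Si](Cl)(C(C)C)C(C)C
Why: Standard silylation gives a hindered aryl silyl ether that tolerates the two Grignard reagents, the organocopper step and the oxidation, and is later removed by fluoride without acid.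

Step 4
Reactants: 5 (3-bromo-2,4-dimethylphenoxy)tri(propan-2-yl)silane; 6 ethylene oxide
Product: 8 2-{2,6-dimethyl-3-[tri(propan-2-yl)silyloxy]phenyl}ethan-1-ol, via arylmagnesium bromide 7 (not isolated)
Conditions: Mg, THF, reflux; then ethylene oxide, CuI (5 mol%), −30 °C to rt
Reagents that add atoms: none
Why: Grignard formation at the di-ortho-substituted bromide and copper-catalysed epoxide opening at carbon attach the C6–C7 arm, as is usual for 2,6-disubstituted arylmagnesium halides.

Step 5
Reactants: 8 2-{2,6-dimethyl-3-[tri(propan-2-yl)silyloxy]phenyl}ethan-1-ol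
Product: 9 [3-(2-bromoethyl)-2,4-dimethylphenoxy]tri(propan-2-yl)silane
Conditions: CBr4, PPh3, CH2Cl2, 0 °C
Reagents that add atoms: tetrabromomethane, BrC(Br)(Br)Br
Why: The Appel reaction converts the primary alcohol into the bromide under neutral conditions that leave the silyl ether untouched.

Step 6
Reactants: 9 [3-(2-bromoethyl)-2,4-dimethylphenoxy]tri(propan-2-yl)silane; 10 propyne; 6 ethylene oxide
Product: 13 (Z)-6-{2,6-dimethyl-3-[tri(propan-2-yl)silyloxy]phenyl}-4-methylhex-3-en-1-ol, via alkylmagnesium bromide 11 (not isolated), via alkenylcopper 12 (not isolated)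
Conditions: Mg, Et2O, reflux; CuBr·SMe2, Et2O/Me2S, −45 °C; propyne, −25 °C; LiC≡CPr, DMPU, then ethylene oxide, −78 to −20 °C
Reagents that add atoms: none
Why: In the Normant carbocupration the alkylcopper adds syn across propyne with the alkyl group on the internal carbon, and the configurationally stable alkenylcopper, activated as a mixed alkynylcuprate, opens ethylene oxide with retention, so the arylethyl and hydroxyethyl arms end up cis (Z).

Step 7
Reactants: 13 (Z)-6-{2,6-dimethyl-3-[tri(propan-2-yl)silyloxy]phenyl}-4-methylhex-3-en-1-ol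
Product: 14 (Z)-6-{2,6-dimethyl-3-[tri(propan-2-yl)silyloxy]phenyl}-4-methylhex-3-enoic acid
Conditions: TEMPO (cat.), PhI(OAc)2, MeCN/H2O, 0 °C to rt
Reagents that add atoms: water, O
Why: Oxoammonium (TEMPO) oxidation takes the primary alcohol through the aldehyde hydrate to the acid under nearly neutral conditions, which keeps the β,γ-alkene in place and (Z).

Step 8
Reactants: 14 (Z)-6-{2,6-dimethyl-3-[tri(propan-2-yl)silyloxy]phenyl}-4-methylhex-3-enoic acid
Product: 15 (Z)-6-(3-hydroxy-2,6-dimethylphenyl)-4-methylhex-3-enoic acid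
Conditions: TBAF, THF, 0 °C; aqueous NH4Cl work-up
Reagents that add atoms: none
Why: Fluoride-mediated desilylation frees the phenol without acid, so the β,γ-unsaturated acid does not protolactonise, and 15 carries the free phenol and free acid needed next, with methyl groups on both C4 and C10 so that neither ortho nor para attack can re-aromatise.

Step 9
Reactants: 15 (Z)-6-(3-hydroxy-2,6-dimethylphenyl)-4-methylhex-3-enoic acid
Product: 16 (8S,9R,10S)-3-oxo-13,14,15,16,18-pentanorlabda-1,4-dien-12,8-olide (ring A is a 4,10-dimethylcyclohexa-1,4-dien-3-one; γ-lactone from C12 to O8; C11 and O8 cis to each other and trans to C20; C17 cis to C20)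
Conditions: chiral ArI(OAc)2 (1.1 equiv, its enantiomer chosen for (8S,9R,10S)-16; Ar = 2,6-bis{[1-oxo-1-(2,4,6-trimethylanilino)propan-2-yl]oxy}phenyl), CH2Cl2/(CF3)2CHOH 4:1, −30 °C
Reagents that add atoms: none
Why: Proposed new method: Ligand exchange of the phenol at trivalent iodine gives an aryloxy-λ3-iodane; as the iodoarene leaves, the para carbon C10 becomes electrophilic, C9 of the (Z)-alkene bonds to it and the carboxyl oxygen captures the tertiary cation developing at C8. The closest known reaction types are iodane-mediated para-dearomatisation of phenols by tethered carbon nucleophiles, enantioselective spirolactonisation with chiral iodoarenes and acid-induced cyclisation of (Z)-homofarnesic-type acids to cis-fused lactones. Ring B closes 6-endo with respect to the alkene through a chair in which the new C9–C10 bond forms perpendicular to the arene, and the γ-lactone closes by five-membered capture of C8 by oxygen, anti to that bond. C8 and C9 are fixed relative to each other by anti addition across the (Z)-alkene (C11 axial, O8 equatorial and cis to C11, C17 axial), C10 relative to C9 by the chair (C20 axial, trans to C11), and the absolute sense by the chiral iodane, which must tell the two arene faces apart. The step needs para (C10) over ortho (C4) attack, both carbons being neighbours of C5: the bulky oxygen-bound iodane screens C4 and para attack gives the more stable cross-conjugated dienone, while methyl groups on both carbons prevent re-aromatisation. A preformed iodane replaces a peracid-driven catalytic cycle so that the alkene is not epoxidised, and the fluorinated alcohol stabilises the cationic intermediates without competing as a nucleophile.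

Step 10
Reactants: 16 (8S,9R,10S)-3-oxo-13,14,15,16,18-pentanorlabda-1,4-dien-12,8-olide
Product: 17 (8S,9R,10S)-3-oxo-13,14,15,16,18-pentanorlabd-4-en-12,8-olide
Conditions: H2 (1 atm), RhCl(PPh3)3 (10 mol%), benzene/EtOH, rt
Reagents that add atoms: none
Why: Homogeneous hydrogenation with RhCl(PPh3)3 reduces the disubstituted C1=C2 bond of a cross-conjugated dienone and leaves the tetrasubstituted C4=C5 enone, as with steroidal 1,4-dien-3-ones.

Step 11
Reactants: 17 (8S,9R,10S)-3-oxo-13,14,15,16,18-pentanorlabd-4-en-12,8-olide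
Product: 18 (8S,9R,10S)-3-oxo-13,14,15,16-tetranorlabd-5-en-12,8-olide
Conditions: KOtBu (1.2 equiv), tBuOH, rt; MeI
Reagents that add atoms: iodomethane, CI
Why: In this deconjugative α-alkylation the thermodynamic dienolate formed by γ-deprotonation at C6 is methylated at C4, giving the gem-dimethyl group and moving the alkene to C5=C6, while the lactone α-protons are several pK units less acidic.

Step 12
Reactants: 18 (8S,9R,10S)-3-oxo-13,14,15,16-tetranorlabd-5-en-12,8-olide
Product: 19 (3R,8S,9R,10S)-13,14,15,16-tetranorlabd-5-ene-3,8,12-triol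
Conditions: LiAlH4, THF, 0 °C to rt
Reagents that add atoms: none
Why: Hydride reduces ketone and lactone in one operation, and axial attack on the C3 carbonyl from the face opposite the axial C4 methyl group gives the equatorial alcohol cis to C20 (3R), as with 4,4-dimethyl-3-oxo steroids.

Step 13
Reactants: 19 (3R,8S,9R,10S)-13,14,15,16-tetranorlabd-5-ene-3,8,12-triol
Product: 21 (3R,8S,9R,10S)-3,8-bis(triethylsilyloxy)-13,14,15,16-tetranorlabd-5-en-12-ol, via tris(triethylsilyl) ether 20 (not isolated)
Conditions: TESOTf, 2,6-lutidine, CH2Cl2, −78 to 0 °C; then MeOH, PPTS, 0 °C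
Reagents that add atoms: triethylsilyl trifluoromethanesulfonate, CC[Si](CC)(CC)OS(=O)(=O)C(F)(F)F
Why: Exhaustive silylation with the silyl triflate covers even the tertiary O8, and mild acid methanolysis then removes only the primary silyl ether; O8 has to be blocked because a C12 sulfonate beside a free O8 would close to the 8,12-ether.

Step 14
Reactants: 21 (3R,8S,9R,10S)-3,8-bis(triethylsilyloxy)-13,14,15,16-tetranorlabd-5-en-12-ol
Product: 22 (3R,5S,6R,8S,9R,10R)-3,8-bis(triethylsilyloxy)-13,14,15,16-tetranorlabdane-6,12-diol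
Conditions: BH3·THF (excess), THF, 0 °C to rt; then NaOH, H2O2, 0 °C to rt
Reagents that add atoms: hydrogen peroxide, OO
Why: In the hydroboration–oxidation boron adds to the less substituted C6 and hydrogen to C5, syn, from the face opposite C20, C17 and the axial C4 methyl group, which sets the trans ring fusion at C5 and the equatorial C6 alcohol cis to H5, as with steroidal 5-enes.

Step 15
Reactants: 22 (3R,5S,6R,8S,9R,10R)-3,8-bis(triethylsilyloxy)-13,14,15,16-tetranorlabdane-6,12-diol
Product: 23 (3R,5S,6R,8S,9R,10R)-6-hydroxy-3,8-bis(triethylsilyloxy)-13,14,15,16-tetranorlabdan-12-yl 4-methylbenzenesulfonate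
Conditions: TsCl, pyridine, DMAP (cat.), CH2Cl2, 0 °C
Reagents that add atoms: 4-methylbenzenesulfonyl chloride, Cc1ccc(cc1)S(Cl)(=O)=O
Why: Sulfonylation is selective for the primary alcohol because the secondary C6 alcohol, flanked by the C4 methyl groups, reacts far more slowly.

Step 16
Reactants: 23 (3R,5S,6R,8S,9R,10R)-6-hydroxy-3,8-bis(triethylsilyloxy)-13,14,15,16-tetranorlabdan-12-yl 4-methylbenzenesulfonate; 24 chloroprene
Product: 26 (3R,5S,6R,8S,9R,10R)-3,8-bis(triethylsilyloxy)labda-13(16),14-dien-6-ol, via buta-1,3-dien-2-ylmagnesium chloride 25 (not isolated)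
Conditions: chloroprene, Mg, ZnCl2 (cat.), BrCH2CH2Br (cat.), THF, reflux; then 23, Li2CuCl4 (5 mol%), THF, −20 °C to rt
Reagents that add atoms: none
Why: Copper-catalysed cross-coupling of a primary alkyl tosylate with the 2-butadienyl Grignard reagent installs C13–C16 in one step, the C6 alkoxide formed by the first equivalent being a spectator.

Step 17
Reactants: 26 (3R,5S,6R,8S,9R,10R)-3,8-bis(triethylsilyloxy)labda-13(16),14-dien-6-ol
Product: 27 (3R,5S,6R,8S,9R,10R)-3,8-bis(triethylsilyloxy)labda-13(16),14-dien-6-yl acetate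
Conditions: Ac2O, DMAP, Et3N, CH2Cl2, rt
Reagents that add atoms: acetic anhydride, CC(=O)OC(C)=O
Why: DMAP-catalysed acylation acetylates the only free hydroxyl group, both other oxygens being silylated.

Step 18
Reactants: 27 (3R,5S,6R,8S,9R,10R)-3,8-bis(triethylsilyloxy)labda-13(16),14-dien-6-yl acetate
Product: 28 (3R,5S,6R,8S,9R,10R)-3,8-dihydroxylabda-13(16),14-dien-6-yl acetate (CNP0351600.2)
Conditions: HF·pyridine, pyridine, THF, 0 °C to rt
Reagents that add atoms: none
Why: Buffered fluoride cleaves both triethylsilyl ethers under non-basic conditions that leave the acetate, the tertiary alcohol and the diene untouched.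

**Compound list**

1 | 2-bromo-1,3-dimethylbenzene | Brc1c(C)cccc1C | starting material
2 | 1-(3-bromo-2,4-dimethylphenyl)ethan-1-one | Brc1c(C)ccc(C(C)=O)c1C | intermediate
3 | 3-bromo-2,4-dimethylphenyl acetate | Brc1c(C)ccc(OC(C)=O)c1C | intermediate
4 | 3-bromo-2,4-dimethylphenol | Brc1c(C)ccc(O)c1C | intermediate
5 | (3-bromo-2,4-dimethylphenoxy)tri(propan-2-yl)silane | Brc1c(C)ccc(O[Si](C(C)C)(C(C)C)C(C)C)c1C | intermediate
6 | ethylene oxide (oxirane) | C1CO1 | starting material
7 | {2,6-dimethyl-3-[tri(propan-2-yl)silyloxy]phenyl}magnesium bromide | Br[Mg]c1c(C)ccc(O[Si](C(C)C)(C(C)C)C(C)C)c1C | intermediate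
8 | 2-{2,6-dimethyl-3-[tri(propan-2-yl)silyloxy]phenyl}ethan-1-ol | OCCc1c(C)ccc(O[Si](C(C)C)(C(C)C)C(C)C)c1C | intermediate
9 | [3-(2-bromoethyl)-2,4-dimethylphenoxy]tri(propan-2-yl)silane | BrCCc1c(C)ccc(O[Si](C(C)C)(C(C)C)C(C)C)c1C | intermediate
10 | propyne | CC#C | starting material
11 | (2-{2,6-dimethyl-3-[tri(propan-2-yl)silyloxy]phenyl}ethyl)magnesium bromide | Br[Mg]CCc1c(C)ccc(O[Si](C(C)C)(C(C)C)C(C)C)c1C | intermediate
12 | (1Z)-(4-{2,6-dimethyl-3-[tri(propan-2-yl)silyloxy]phenyl}-2-methylbut-1-en-1-yl)copper (as its MgBr2/Me2S complex) | [Cu]/C=C(C)\CCc1c(C)ccc(O[Si](C(C)C)(C(C)C)C(C)C)c1C | intermediate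
13 | (Z)-6-{2,6-dimethyl-3-[tri(propan-2-yl)silyloxy]phenyl}-4-methylhex-3-en-1-ol | OCC/C=C(C)\CCc1c(C)ccc(O[Si](C(C)C)(C(C)C)C(C)C)c1C | intermediate
14 | (Z)-6-{2,6-dimethyl-3-[tri(propan-2-yl)silyloxy]phenyl}-4-methylhex-3-enoic acid | OC(=O)C/C=C(C)\CCc1c(C)ccc(O[Si](C(C)C)(C(C)C)C(C)C)c1C | intermediate
15 | (Z)-6-(3-hydroxy-2,6-dimethylphenyl)-4-methylhex-3-enoic acid | OC(=O)C/C=C(C)\CCc1c(C)ccc(O)c1C | intermediate
16 | (8S,9R,10S)-3-oxo-13,14,15,16,18-pentanorlabda-1,4-dien-12,8-olide | O=C3C[C@@H]1[C@]2(C)C=CC(=O)C(C)=C2CC[C@]1(C)O3 | intermediate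
17 | (8S,9R,10S)-3-oxo-13,14,15,16,18-pentanorlabd-4-en-12,8-olide | O=C3C[C@@H]1[C@]2(C)CCC(=O)C(C)=C2CC[C@]1(C)O3 | intermediate
18 | (8S,9R,10S)-3-oxo-13,14,15,16-tetranorlabd-5-en-12,8-olide | O=C3C[C@@H]1[C@]2(C)CCC(=O)C(C)(C)C2=CC[C@]1(C)O3 | intermediate
19 | (3R,8S,9R,10S)-13,14,15,16-tetranorlabd-5-ene-3,8,12-triol | OCC[C@@H]1[C@]2(C)CC[C@@H](O)C(C)(C)C2=CC[C@]1(C)O | intermediate
20 | (3R,8S,9R,10S)-3,8,12-tris(triethylsilyloxy)-13,14,15,16-tetranorlabd-5-ene | CC[Si](CC)(CC)OCC[C@@H]1[C@]2(C)CC[C@@H](O[Si](CC)(CC)CC)C(C)(C)C2=CC[C@]1(C)O[Si](CC)(CC)CC | intermediate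
21 | (3R,8S,9R,10S)-3,8-bis(triethylsilyloxy)-13,14,15,16-tetranorlabd-5-en-12-ol | OCC[C@@H]1[C@]2(C)CC[C@@H](O[Si](CC)(CC)CC)C(C)(C)C2=CC[C@]1(C)O[Si](CC)(CC)CC | intermediate
22 | (3R,5S,6R,8S,9R,10R)-3,8-bis(triethylsilyloxy)-13,14,15,16-tetranorlabdane-6,12-diol | OCC[C@@H]1[C@]2(C)CC[C@@H](O[Si](CC)(CC)CC)C(C)(C)[C@H]2[C@H](O)C[C@]1(C)O[Si](CC)(CC)CC | intermediate
23 | (3R,5S,6R,8S,9R,10R)-6-hydroxy-3,8-bis(triethylsilyloxy)-13,14,15,16-tetranorlabdan-12-yl 4-methylbenzenesulfonate | Cc1ccc(cc1)S(=O)(=O)OCC[C@@H]1[C@]2(C)CC[C@@H](O[Si](CC)(CC)CC)C(C)(C)[C@H]2[C@H](O)C[C@]1(C)O[Si](CC)(CC)CC | intermediate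
24 | chloroprene (2-chlorobuta-1,3-diene) | C=CC(Cl)=C | starting material
25 | buta-1,3-dien-2-ylmagnesium chloride | C=CC(=C)[Mg]Cl | intermediate
26 | (3R,5S,6R,8S,9R,10R)-3,8-bis(triethylsilyloxy)labda-13(16),14-dien-6-ol | C=CC(=C)CC[C@@H]1[C@]2(C)CC[C@@H](O[Si](CC)(CC)CC)C(C)(C)[C@H]2[C@H](O)C[C@]1(C)O[Si](CC)(CC)CC | intermediate
27 | (3R,5S,6R,8S,9R,10R)-3,8-bis(triethylsilyloxy)labda-13(16),14-dien-6-yl acetate | C=CC(=C)CC[C@@H]1[C@]2(C)CC[C@@H](O[Si](CC)(CC)CC)C(C)(C)[C@H]2[C@H](OC(C)=O)C[C@]1(C)O[Si](CC)(CC)CC | intermediate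
28 | (3R,5S,6R,8S,9R,10R)-3,8-dihydroxylabda-13(16),14-dien-6-yl acetate (CNP0351600.2) | C=CC(=C)CC[C@@H]1[C@]2(C)CC[C@@H](O)C(C)(C)[C@H]2[C@H](OC(C)=O)C[C@]1(C)O | target

**Step count**

Total: 18 steps. Longest linear sequence: 18 steps, from 1 to 28; the route is fully linear, with ethylene oxide, propyne and chloroprene entering as reagents.

**Steps most likely to fail, with fallbacks**

Step 9. The tethered alkene may fail to intercept the oxidised phenol before solvent or ortho attack takes over, or the reagent may not discriminate the two arene faces. The fallback uses known reactions only, sets out from 15 and rejoins at 17, so it replaces steps 9 and 10. Compound 15 is oxidised with PhI(OAc)2 in aqueous MeCN, where water adds at C10, to the para-quinol acid F1. Its disubstituted ring alkene is hydrogenated with H2 and RhCl(PPh3)3 to the 4-hydroxy enone acid F2. CBS reduction with catecholborane and the (S)-methyl oxazaborolidine should give the 3R allylic diol acid F3; either carbinol configuration would serve, and the tertiary carbinol epimers are irrelevant. TBSCl and imidazole give the bis-silyl derivative F4, whose silyl ester is cleaved with K2CO3 in aqueous MeOH to the silyl ether acid F5. SnCl4 in CH2Cl2 at −78 °C then ionises the tertiary allylic alcohol; in this classical allyl-cation-initiated olefin cyclisation C9 of the (Z)-alkene adds to C10 and the acid traps C8, giving the tricyclic silyl ether lactone F6. F6 is separated by chromatography from the diastereomer with the mirror-image C8/C9/C10 triad, the C3 carbinol serving as resolving handle. TBAF gives the allylic alcohol lactone F7, and MnO2 oxidises it to 17.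

Step 14. Borane addition to a trisubstituted alkene lying between two quaternary carbons may be slow, and the facial preference may be eroded by the axial C11 arm. The fallback sets out from 21 and rejoins at 22. Epoxidation with mCPBA and NaHCO3, a small electrophile that attacks the face opposite C20, gives the 5,6-epoxide F8. Reductive opening with Cp2TiCl (trivalent titanium, generated from Cp2TiCl2 and Mn) and water as hydrogen-atom source then cleaves the C5–O bond to the tertiary C5 radical, which takes up hydrogen on the less hindered face. This formal anti-Markovnikov hydration through radical epoxide opening leads to 22.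

Step 16. The dienyl Grignard reagent may oligomerise or couple sluggishly, and the magnesium alkoxide at C6 may slow the copper-catalysed substitution. The fallback sets out from 23 and rejoins at 26. Displacement of the tosylate with lithium acetylide–ethylenediamine complex in DMSO gives the terminal alkyne F9. Enyne cross-metathesis with ethylene (1 atm) and the second-generation Grubbs catalyst, RuCl2(H2IMes)(PCy3)(=CHPh), then converts the terminal alkyne into the 2-substituted buta-1,3-diene 26.

**Further compounds**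

F1 | step 9 | (Z)-6-(6-hydroxy-2,6-dimethyl-3-oxocyclohexa-1,4-dien-1-yl)-4-methylhex-3-enoic acid (racemic) | OC(=O)C/C=C(C)\CCC1=C(C)C(=O)C=CC1(C)O
F2 | step 9 | (Z)-6-(6-hydroxy-2,6-dimethyl-3-oxocyclohex-1-en-1-yl)-4-methylhex-3-enoic acid (racemic) | OC(=O)C/C=C(C)\CCC1=C(C)C(=O)CCC1(C)O
F3 | step 9 | (Z)-6-[(3R)-3,6-dihydroxy-2,6-dimethylcyclohex-1-en-1-yl]-4-methylhex-3-enoic acid (both epimers at the tertiary carbinol) | OC(=O)C/C=C(C)\CCC1=C(C)[C@H](O)CCC1(C)O
F4 | step 9 | tert-butyldimethylsilyl (Z)-6-[(3R)-3-(tert-butyldimethylsilyloxy)-6-hydroxy-2,6-dimethylcyclohex-1-en-1-yl]-4-methylhex-3-enoate | CC(C)(C)[Si](C)(C)OC(=O)C/C=C(C)\CCC1=C(C)[C@H](O[Si](C)(C)C(C)(C)C)CCC1(C)O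
F5 | step 9 | (Z)-6-[(3R)-3-(tert-butyldimethylsilyloxy)-6-hydroxy-2,6-dimethylcyclohex-1-en-1-yl]-4-methylhex-3-enoic acid | OC(=O)C/C=C(C)\CCC1=C(C)[C@H](O[Si](C)(C)C(C)(C)C)CCC1(C)O
F6 | step 9 | (3R,8S,9R,10S)-3-(tert-butyldimethylsilyloxy)-13,14,15,16,18-pentanorlabd-4-en-12,8-olide | O=C3C[C@@H]1[C@]2(C)CC[C@@H](O[Si](C)(C)C(C)(C)C)C(C)=C2CC[C@]1(C)O3
F7 | step 9 | (3R,8S,9R,10S)-3-hydroxy-13,14,15,16,18-pentanorlabd-4-en-12,8-olide | O=C3C[C@@H]1[C@]2(C)CC[C@@H](O)C(C)=C2CC[C@]1(C)O3
F8 | step 14 | 5,6-epoxide of 21, oxygen on the face opposite C20: (3R,8S,9R,10S)-5,6-epoxy-3,8-bis(triethylsilyloxy)-13,14,15,16-tetranorlabdan-12-ol | OCC[C@@H]1[C@]2(C)CC[C@@H](O[Si](CC)(CC)CC)C(C)(C)[C@]23O[C@@H]3C[C@]1(C)O[Si](CC)(CC)CC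
F9 | step 16 | (3R,5S,6R,8S,9R,10R)-3,8-bis(triethylsilyloxy)-15,16-dinorlabd-13-yn-6-ol (terminal alkyne on C12) | C#CCC[C@@H]1[C@]2(C)CC[C@@H](O[Si](CC)(CC)CC)C(C)(C)[C@H]2[C@H](O)C[C@]1(C)O[Si](CC)(CC)CC
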